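## Structural features

Mitorubrinic acid is a 6H-isochromene-6,8(7H)-dione (an azaphilone). Carbocyclic ring A (C4a, C5, C6, C7, C8, C8a) carries ketones at C6 and C8 and is fused along C4a–C8a to ring B (C1, O2, C3, C4), a fully unsaturated pyran tied to ring A through the C4a=C5 double bond, so that O2 and the C6 carbonyl are the two ends of one long vinylogous ester. C3 carries an (E)-acrylic acid; C7 carries a methyl group and the oxygen of an orsellinate (2,4-dihydroxy-6-methylbenzoate) ester. C7 is the only stereocentre: it is quaternary, R-configured, sits between the two ring carbonyls and has no stereogenic neighbour. It cannot epimerise by enolisation, but its configuration rests only on the difference between the C6 arm and the C8 arm, so any intermediate in which these arms become equivalent or exchange erases it. Fragile features are the electrophilic C1 and C3 of the pyran (attacked by amines and other nucleophiles), the 2,2-disubstituted 1,3-diketone (retro-Claisen cleavage by alkoxides), the polyene (no hydrogenation once present) and the tertiary ester of a 2,6-disubstituted benzoic acid, the hardest acylation in the molecule. The real difficulty is threefold: an oxygenated quaternary centre as one enantiomer, a doubly hindered ester, and a ring B closure that puts oxygen on C1 and carbon on C4a and not the reverse. The key step exploits the cyclohexane-1,3,5-trione oxygen pattern of ring A: C6–C7–C8 is a 2-acyloxy-2-methylmalonyl unit and C5–C4a–C8a is the three-carbon unit of a methyl ketone, so two acylations (C8 to C8a, C6 to C5) build ring A at the right oxidation level with C7 and its ester already complete.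

## Logic of the disconnections

25 ⇒ 24. The O–C bonds of the tert-butyl ester and of the two methoxymethyl acetals are cut. The free acid and phenols would interfere with the amide base, the sulfonylation and the palladium/copper coupling, and all three groups fall together in acid, which the isochromenedione tolerates; hydrogenolysis, fluoride or basic nucleophiles would endanger the polyene or the pyran. The demand on the forward step is acidolysis that leaves the tertiary aryl ester alone.

24 ⇒ 22 (through 23). The O2–C3 bond is cut and the oxygen on C1 is traced back to nitrogen. Ring B then arises by addition of the C1 enol oxygen across a C3≡C4 triple bond, which already holds the correct oxidation level, so no redox step is needed and a bicycle becomes a monocycle. The forward step must exchange nitrogen for oxygen at C1 under mild aqueous acid and close in the 6-endo sense; the polarisation of the ynenone (C3 is the δ-carbon of the C6 dienone) supports this.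

22 ⇒ 17 + 21. The C4–C4a bond is cut. A ketone enolate as C4 donor was not adopted: the most electrophilic carbon of 16 toward carbon nucleophiles is C1, and attack there would put carbon on C1 and oxygen on C4a, the wrong pyran. An sp–sp2 coupling avoids any free carbon nucleophile, is convergent and delivers the side chain complete with its E alkene. It demands a leaving group on C4a and a terminal alkyne in 21.

17 ⇒ 16. The O–S bond is cut: the enol oxygen on C4a of the β-diketone is activated as a sulfonate. The demand is regioselectivity, sulfonylation of the oxygen on C4a and not of the one on C6.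

16 ⇒ 13 + 14 (through 15). The C8–C8a and C5–C6 bonds are cut, which dissolves ring A into a malonyl half-ester chloride and a four-carbon enaminone. The cut follows the 1,3,5-trioxygenation of ring A; 14 brings C1 at the aldehyde oxidation level and makes the two methylene positions of the trione different, and 13 brings C7 with its ester intact. The forward step must form the two bonds in a fixed order (acid chloride to C8a first, ester to C5 second), because this order alone decides which carboxyl carbon becomes C8 and therefore the configuration of C7 in the ring.

13 ⇒ 12 ⇒ 11. The C–Cl bond and then the O–CH2Ph bond are cut. One carboxyl group out of three ester functions must be set free; a benzyl ester can be removed by hydrogenolysis without acid or base, so no ester exchange between the two carboxyl groups on C7 (which would amount to racemisation) can occur. The chloride must be made without HCl because of the acetal protecting groups.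

11 ⇒ 6 + 9 (through 10). The ester bond between the C7 oxygen and the aroyl carbon is cut. The doubly hindered esterification is thereby moved to the start, onto a small and robust hydroxy diester, instead of the sensitive bicycle. It demands a very reactive acyl donor and a hydroxyl partner that has no free carboxylic acid.

6 ⇒ 4 (through 5) ⇒ 3 ⇒ 1 + 2. Cut in turn are the benzyl–oxygen bond and the acetal of the dioxolanone, then the bond from C7 to the methyl ester carbon, then the acetal C–O bonds. The configuration of 1 is stored in the acetal carbon of 3 while C7 becomes trigonal, and the acetal returns it on acylation. This requires the electrophile to enter trans to the tert-butyl group, and ring opening that touches only the lactone carbonyl.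

9 ⇒ 7 (through 8). The two acetal C–O bonds on the phenols are cut; the acid is protected and released in the same operation.

21 ⇒ 20 ⇒ 18 + 19. The C–Si bond and then the C=C bond of the enoate are cut; a phosphonate olefination of a silyl-protected ynal gives the E enyne from two commercial components.

## Other disconnections considered

Alternative 1: The cut runs through the orsellinate itself: the acyl C–O bond at the C7 oxygen and the C1'–C6' bond of the arene. In the forward direction the tertiary alcohol A3 would be heated with the diketo-dioxinone A2; loss of acetone gives an acylketene that is captured by the C7 hydroxyl, and the resulting 3,5,7-trioxooctanoate would close by aldol condensation and aromatise to A1, the tert-butyl ester of the target. In its favour, an acylketene is a small, neutral and very reactive acyl donor, so the hindered esterification that burdens step 5 of the chosen plan becomes an easy one, and no phenol protecting groups are needed. On the ester bond itself this alternative is the better of the two. Against it here, it does nothing for ring A or the stereocentre: A3 must first be obtained as one enantiomer by other chemistry, and is then exposed late to about 110 °C and to the base or acid of the aromatisation with a free tertiary ketol and an electrophilic pyran. In structure, the chosen plan never has a free C7 hydroxyl on the bicycle. In mechanism, both depend on acyl transfer to a tertiary oxygen, the alternative with the better donor. In step economy, the alternative saves the phenol protection and ends with a single ester cleavage, which is at least equal for the last stages, but A2 and A3 each need their own multistep preparation. The acylketene idea is kept as the fallback for step 5.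

Alternative 2: The cut is O2–C1 of ring B together with the whole acrylic acid, traced back to a 5-silylfuran joined through a methylene group (the future C4) to the aromatic aldehyde A4. Forward, singlet oxygen would turn A4 into the hydroxybutenolide A5, the ring form of a (Z)-4-oxo-2-enoic acid; acid would open it, equilibrate the alkene to E and condense the oxygen on C3 with the ortho formyl carbon C1 to give the anhydrobase A6. In its favour, ring B and the unprotected acrylic acid arise in one operation from a flat, robust arene, and the sense of the ring closure is unambiguous because the formyl carbon is the only electrophile. On that point it is better than the chosen plan, whose step 9 must distinguish two enol oxygens. Against it, A6 is achiral and at the arene oxidation level: C7 would still have to be oxygenated by an oxidative dearomatisation whose facial selectivity depends on a chiral reagent, on a substrate with a free acid and an oxidisable diene, and the hindered ester would then have to be made on the core. In structure, the alternative builds the periphery first and the stereocentre last, the chosen plan the reverse. In mechanism, its ring closure is a plain carbonyl condensation and more secure than step 13, but its stereocentre is reagent-controlled and not taken from the chiral pool. In step count, the way to the bicyclic skeleton is probably shorter, yet the two hardest operations remain after its key step.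

Alternative 3: The cut is the C7–C8 bond. Forward, a chiral triazolylidene carbene would add to the formyl group of A7 (the future C8); the acyl-anion equivalent would add to the methyl ketone carbonyl (C7) of the 2,3-dioxobutylidene arm and release the catalyst, giving the tertiary ketol A8, which is the same compound as A3. In its favour, the step is catalytic, forms ring A and the stereocentre together without stoichiometric chiral material, and intramolecular aldehyde–ketone benzoin closures to six-membered tertiary ketols are established. In forming ring A in a single step it is the equal of the chosen key step, and it is the more atom-economical since nothing is expelled. Against it, the formyl group of A7 is a vinylogous formate and a poor partner for the carbene, while C1 of the same pyran is a conjugate acceptor for it; the 1,2-diketone offers a second carbonyl (C6, five-membered closure) and an enolisable methyl group; and the enantioselectivity would depend on a catalyst–substrate fit that cannot be predicted for this planar push–pull substrate. In the chosen plan the configuration follows from a substrate-controlled acylation and from constitution. A8 would still need the hindered acylation, and A7 itself is not a simple compound, so the apparent gain in steps is uncertain.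

Key step: step 8

Remark on the chemistry: atom numbers C1 to C8a refer to the isochromene skeleton of 25 throughout. The configurations of 13 (R), 16 (R) and the choice of (S)-lactic acid were checked against C7 of 25 (R): with retention in step 2 the lactate carboxyl carbon becomes C8 and the new ester carbon becomes C6, which is consistent, so these structures are used unchanged.

Remark on the chemistry: 16 is drawn as the triketone and 23 as the hydroxymethylene dione although both should exist as enol tautomers, and the exocyclic C=C of 15, 16, 17, 22 and 23 is drawn without a descriptor because rotation about it is easy in these push–pull systems; neither point affects C7.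

Step 1
Reactants: 1 (S)-lactic acid; 2 pivalaldehyde (2,2-dimethylpropanal)
Product: 3 (2S,5S)-2-tert-butyl-5-methyl-1,3-dioxolan-4-one (cis)
Conditions: TsOH·H2O (cat.), H2SO4 (cat.), pentane, reflux, Dean–Stark; crystallisation from pentane/Et2O at −78 °C
Reagents that add atoms: none
Why: Acid-catalysed acetalisation with removal of water; under equilibrating conditions the cis-2,5-disubstituted dioxolanone should predominate, so the new acetal centre (2S) is set by thermodynamic control relative to the lactate centre, and low-temperature crystallisation should remove the trans isomer.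

Step 2
Reactants: 3 (2S,5S)-2-tert-butyl-5-methyl-1,3-dioxolan-4-one
Product: 4 methyl (2S,4R)-2-tert-butyl-4-methyl-5-oxo-1,3-dioxolane-4-carboxylate
Conditions: LiN(iPr)2 (1.05 equiv), THF, −78 °C; then ClCO2Me, −78 °C; aq NH4Cl
Reagents that add atoms: methyl chloroformate, COC(=O)Cl
Why: C-Acylation of a lactone enolate by a chloroformate under the principle of self-regeneration of stereocentres: the enolate is planar at the former lactate carbon, the tert-butyl group on the acetal carbon shields one face, and the electrophile should enter trans to it, where the hydrogen was (net retention); the product has no α-hydrogen, so it cannot be acylated again or epimerise.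

Step 3
Reactants: 4 methyl (2S,4R)-2-tert-butyl-4-methyl-5-oxo-1,3-dioxolane-4-carboxylate
Product: 6 benzyl methyl (2R)-2-hydroxy-2-methylpropanedioate, via hydroxy acid 5 (not isolated)
Conditions: LiOH (1.0 equiv), THF/H2O, 0 °C; evaporate; then BnBr, Bu4NI (cat.), DMF, rt
Reagents that add atoms: lithium hydroxide, [Li+].[OH-]; benzyl bromide, BrCc1ccccc1
Why: Saponification followed by carboxylate alkylation: hydroxide should attack the acylal-type lactone carbonyl (activated, hemiacetal leaving group that collapses to pivalaldehyde) much faster than the hindered methyl ester, and the SN2 benzylation of the carboxylate uses no alkoxide, so the two carboxyl groups on the stereocentre cannot exchange their ester groups and the configuration is kept.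

Step 4
Reactants: 7 orsellinic acid (2,4-dihydroxy-6-methylbenzoic acid)
Product: 9 2,4-bis(methoxymethoxy)-6-methylbenzoic acid, via methoxymethyl ester 8 (not isolated)
Conditions: NaH (3.3 equiv), MOMCl (3.3 equiv), THF/DMF, 0 °C→rt; then KOH, MeOH/H2O, 50 °C; cold aq HCl to pH 4
Reagents that add atoms: chloromethyl methyl ether, COCCl; potassium hydroxide, [K+].[OH-]
Why: Williamson-type O-alkylation of the trisodium salt protects both phenols (including the chelated ortho one) and the acid; the alkoxymethyl ester is an activated ester and should be saponified (hydroxide oxygen entering the carboxyl group on acyl cleavage) while the aryl acetals are stable to base.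

Step 5
Reactants: 9 2,4-bis(methoxymethoxy)-6-methylbenzoic acid; 6 benzyl methyl (2R)-2-hydroxy-2-methylpropanedioate
Product: 11 benzyl methyl (2R)-2-{[2,4-bis(methoxymethoxy)-6-methylbenzoyl]oxy}-2-methylpropanedioate, via aroyl chloride 10 (not isolated)
Conditions: 9, 1-chloro-N,N,2-trimethylprop-1-en-1-amine, CH2Cl2, 0 °C; then 6, Et3N, DMAP (cat.), CH2Cl2, 0→40 °C
Reagents that add atoms: none
Why: The α-chloroenamine converts the acid into the aroyl chloride under neutral conditions without HCl, which the acetals need; DMAP-catalysed acylation (acylpyridinium) of the tertiary but fairly acidic α-hydroxy malonate should then give the ester, and no bond to the stereocentre is broken.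

Step 6
Reactants: 11 benzyl methyl (2R)-2-{[2,4-bis(methoxymethoxy)-6-methylbenzoyl]oxy}-2-methylpropanedioate
Product: 12 (2S)-2-{[2,4-bis(methoxymethoxy)-6-methylbenzoyl]oxy}-3-methoxy-2-methyl-3-oxopropanoic acid
Conditions: H2 (1 atm), 10% Pd/C, EtOAc, rt; concentrate below 25 °C
Reagents that add atoms: none
Why: Hydrogenolysis of a benzyl ester under neutral conditions; the acetals, the aryl ester and the methyl ester are inert and no alkene is present yet; the half-acid is kept cold and used at once to avoid decarboxylation (the descriptor changes only because of the priority rules).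

Step 7
Reactants: 12 (2S)-2-{[2,4-bis(methoxymethoxy)-6-methylbenzoyl]oxy}-3-methoxy-2-methyl-3-oxopropanoic acid
Product: 13 methyl (2R)-2-{[2,4-bis(methoxymethoxy)-6-methylbenzoyl]oxy}-3-chloro-2-methyl-3-oxopropanoate
Conditions: 1-chloro-N,N,2-trimethylprop-1-en-1-amine (1.1 equiv), CH2Cl2, 0 °C→rt; evaporate, use crude
Reagents that add atoms: 1-chloro-N,N,2-trimethylprop-1-en-1-amine, CC(C)=C(Cl)N(C)C
Why: Neutral conversion of a carboxylic acid into its chloride by an α-chloroenamine, free of HCl; the α-carbon is quaternary, so neither ketene formation nor racemisation is possible.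

Step 8
Reactants: 13 methyl (2R)-2-{[2,4-bis(methoxymethoxy)-6-methylbenzoyl]oxy}-3-chloro-2-methyl-3-oxopropanoate; 14 (E)-4-(dimethylamino)but-3-en-2-one
Product: 16 (1R)-3-[(dimethylamino)methylidene]-1-methyl-2,4,6-trioxocyclohexyl 2,4-bis(methoxymethoxy)-6-methylbenzoate, via C-acylated enaminone 15 (not isolated)
Conditions: Et3N (1.5 equiv), toluene, 0→50 °C; filter, concentrate; then LiN(SiMe3)2 (2.2 equiv), THF, −78→−20 °C; AcOH
Reagents that add atoms: none
Why: The neutral enaminone 14 reacts as a vinylogous amide at its α-carbon (C8a) with the acid chloride carbon of 13 (C8), and triethylamine removes the proton from the iminium adduct to restore the push–pull alkene of 15, any O-acyl isomer being able to revert and funnel to the C-acyl product, while the much less electrophilic methyl ester stays intact. LiN(SiMe3)2 then deprotonates the only enolisable position of 15, the acetyl methyl group (C5), and this enolate adds to the ester carbonyl (C6); loss of methoxide and deprotonation of the new β-diketone by the second equivalent of base should make the closure irreversible. The closest known chemistry is the C-acylation of tertiary enaminones by acid chlorides followed by a Dieckmann (intramolecular Claisen) condensation of a δ-keto ester to a cyclohexane-1,3-dione, and deprotonation of the methyl group of such enaminones by this base is established. Ring A closes in the 6-(enolendo)-exo-trig mode. No stereocentre is created: C7 comes unchanged from 13, is quaternary and cannot enolise, and its configuration in the ring follows only from constitution, the former acid chloride carbon becoming C8 and the ester carbon C6. The step therefore needs chemoselectivity in exactly this order, which is secured by running the first acylation without strong base (an enolate of 14 would be acylated at C5 and lead to the mirror-image ring) and adding the amide base only when 13 is consumed; a symmetric trione, which would erase the stereochemical information, is never formed because C1 is present from the start. Attack of the enolate on the aroyl ester, or a shift of the aroyl group to the neighbouring enolate oxygen, should be held back by the two ortho substituents of the aroyl group, and retro-Claisen opening of the product is disfavoured because both carbonyls next to C7 are deactivated (C6 within the diketonate, C8 as a vinylogous amide).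

Step 9
Reactants: 16 (1R)-3-[(dimethylamino)methylidene]-1-methyl-2,4,6-trioxocyclohexyl 2,4-bis(methoxymethoxy)-6-methylbenzoate
Product: 17 (1R)-3-[(dimethylamino)methylidene]-1-methyl-2,6-dioxo-4-[(trifluoromethanesulfonyl)oxy]cyclohex-4-en-1-yl 2,4-bis(methoxymethoxy)-6-methylbenzoate
Conditions: PhNTf2, Et3N, DMAP (cat.), CH2Cl2, 0 °C→rt
Reagents that add atoms: N-phenylbis(trifluoromethanesulfonimide), O=S(=O)(N(c1ccccc1)S(=O)(=O)C(F)(F)F)C(F)(F)F
Why: O-Sulfonylation of a cyclic β-diketone to a β-triflyloxy enone; the oxygen on C4a should react because it is the more electron-rich one (it receives donation from the enolate and from the enamine nitrogen) and the less hindered one, whereas the oxygen on C6 lies next to the quaternary C7 with its bulky aroyloxy group and is inductively deactivated, and the mild triflimide reagent should leave the vinylogous amide untouched.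

Step 10
Reactants: 18 3-(trimethylsilyl)prop-2-ynal; 19 tert-butyl 2-(diethoxyphosphoryl)acetate
Product: 20 tert-butyl (2E)-5-(trimethylsilyl)pent-2-en-4-ynoate
Conditions: 19, NaH, THF, 0 °C; then 18, −78→0 °C
Reagents that add atoms: none
Why: Horner–Wadsworth–Emmons olefination; the stabilised phosphonate anion should give the E enoate under thermodynamic control of the oxaphosphetane, and the silyl group protects the alkyne terminus from base.

Step 11
Reactants: 20 tert-butyl (2E)-5-(trimethylsilyl)pent-2-en-4-ynoate
Product: 21 tert-butyl (2E)-pent-2-en-4-ynoate
Conditions: K2CO3 (cat.), MeOH, 0 °C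
Reagents that add atoms: none
Why: Methoxide-catalysed protodesilylation of an alkynylsilane; the tert-butyl ester does not transesterify under these conditions and the short reaction time at 0 °C should keep conjugate addition of methanol negligible.

Step 12
Reactants: 17 (1R)-3-[(dimethylamino)methylidene]-1-methyl-2,6-dioxo-4-[(trifluoromethanesulfonyl)oxy]cyclohex-4-en-1-yl 2,4-bis(methoxymethoxy)-6-methylbenzoate; 21 tert-butyl (2E)-pent-2-en-4-ynoate
Product: 22 (1R)-4-[(3E)-5-tert-butoxy-5-oxopent-3-en-1-yn-1-yl]-3-[(dimethylamino)methylidene]-1-methyl-2,6-dioxocyclohex-4-en-1-yl 2,4-bis(methoxymethoxy)-6-methylbenzoate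
Conditions: Pd(PPh3)2Cl2 (5 mol%), CuI (10 mol%), Et3N, THF, rt
Reagents that add atoms: none
Why: Sonogashira coupling forms C4–C4a: the electron-poor enol triflate should add readily to zerovalent palladium, the copper acetylide of 21 transmetalates, and neither the tertiary amine nor the acetylide is a nucleophile that exchanges at C1, so the regiochemical problem of a free carbon nucleophile does not arise.

Step 13
Reactants: 22 (1R)-4-[(3E)-5-tert-butoxy-5-oxopent-3-en-1-yn-1-yl]-3-[(dimethylamino)methylidene]-1-methyl-2,6-dioxocyclohex-4-en-1-yl 2,4-bis(methoxymethoxy)-6-methylbenzoate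
Product: 24 (7R)-3-[(1E)-3-tert-butoxy-3-oxoprop-1-en-1-yl]-7-methyl-6,8-dioxo-7,8-dihydro-6H-isochromen-7-yl 2,4-bis(methoxymethoxy)-6-methylbenzoate, via hydroxymethylene dione 23 (not isolated)
Conditions: 1 M aq HCl, THF, 0 °C→rt; then CuI (10 mol%), iPr2NEt (cat.), CH2Cl2, rt
Reagents that add atoms: water, O
Why: Aqueous acid hydrolyses the vinylogous amide by addition–elimination at C1 (iminium, carbinolamine, loss of dimethylamine) to the hydroxymethylene compound 23, a formyl alkynyl vinylogous acid of the kind whose cycloisomerisation is the established ring B closure of azaphilones; its enol oxygen should add to C3, the δ-carbon of the C6 ynenone, in a 6-endo-dig oxa-Michael closure assisted by π-activation of the alkyne by copper, and protonation at C4 gives the pyran without any redox change.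

Step 14
Reactants: 24 (7R)-3-[(1E)-3-tert-butoxy-3-oxoprop-1-en-1-yl]-7-methyl-6,8-dioxo-7,8-dihydro-6H-isochromen-7-yl 2,4-bis(methoxymethoxy)-6-methylbenzoate
Product: 25 mitorubrinic acid, (2E)-3-{(7R)-7-[(2,4-dihydroxy-6-methylbenzoyl)oxy]-7-methyl-6,8-dioxo-7,8-dihydro-6H-isochromen-3-yl}prop-2-enoic acid
Conditions: CF3CO2H/CH2Cl2/H2O, 0 °C→rt
Reagents that add atoms: none
Why: Global acidolysis: the tert-butyl ester is cleaved through the tert-butyl cation and the two methoxymethyl acetals are hydrolysed, while the isochromenedione, the hindered tertiary aryl ester and the quaternary stereocentre should be stable to non-nucleophilic acid.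

Compound list

1 | (S)-lactic acid | C[C@H](O)C(=O)O | starting material
2 | pivalaldehyde (2,2-dimethylpropanal) | CC(C)(C)C=O | starting material
3 | (2S,5S)-2-tert-butyl-5-methyl-1,3-dioxolan-4-one | C[C@@H]1O[C@H](C(C)(C)C)OC1=O | intermediate
4 | methyl (2S,4R)-2-tert-butyl-4-methyl-5-oxo-1,3-dioxolane-4-carboxylate | C[C@]1(C(=O)OC)O[C@H](C(C)(C)C)OC1=O | intermediate
5 | (2S)-2-hydroxy-3-methoxy-2-methyl-3-oxopropanoic acid (formed as its lithium salt) | COC(=O)[C@@](C)(O)C(=O)O | intermediate
6 | benzyl methyl (2R)-2-hydroxy-2-methylpropanedioate | COC(=O)[C@@](C)(O)C(=O)OCc1ccccc1 | intermediate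
7 | orsellinic acid (2,4-dihydroxy-6-methylbenzoic acid) | Cc1cc(O)cc(O)c1C(=O)O | starting material
8 | methoxymethyl 2,4-bis(methoxymethoxy)-6-methylbenzoate | Cc1cc(OCOC)cc(OCOC)c1C(=O)OCOC | intermediate
9 | 2,4-bis(methoxymethoxy)-6-methylbenzoic acid | Cc1cc(OCOC)cc(OCOC)c1C(=O)O | intermediate
10 | 2,4-bis(methoxymethoxy)-6-methylbenzoyl chloride | Cc1cc(OCOC)cc(OCOC)c1C(=O)Cl | intermediate
11 | benzyl methyl (2R)-2-{[2,4-bis(methoxymethoxy)-6-methylbenzoyl]oxy}-2-methylpropanedioate | COC(=O)[C@@](C)(OC(=O)c1c(C)cc(OCOC)cc1OCOC)C(=O)OCc1ccccc1 | intermediate
12 | (2S)-2-{[2,4-bis(methoxymethoxy)-6-methylbenzoyl]oxy}-3-methoxy-2-methyl-3-oxopropanoic acid | COC(=O)[C@@](C)(OC(=O)c1c(C)cc(OCOC)cc1OCOC)C(=O)O | intermediate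
13 | methyl (2R)-2-{[2,4-bis(methoxymethoxy)-6-methylbenzoyl]oxy}-3-chloro-2-methyl-3-oxopropanoate | COC(=O)[C@@](C)(OC(=O)c1c(C)cc(OCOC)cc1OCOC)C(=O)Cl | intermediate
14 | (E)-4-(dimethylamino)but-3-en-2-one | CC(=O)/C=C/N(C)C | starting material
15 | methyl (2S)-2-{[2,4-bis(methoxymethoxy)-6-methylbenzoyl]oxy}-4-[(dimethylamino)methylidene]-2-methyl-3,5-dioxohexanoate | COC(=O)[C@@](C)(OC(=O)c1c(C)cc(OCOC)cc1OCOC)C(=O)C(=CN(C)C)C(C)=O | intermediate
16 | (1R)-3-[(dimethylamino)methylidene]-1-methyl-2,4,6-trioxocyclohexyl 2,4-bis(methoxymethoxy)-6-methylbenzoate | CN(C)C=C1C(=O)CC(=O)[C@@](C)(OC(=O)c2c(C)cc(OCOC)cc2OCOC)C1=O | intermediate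
17 | (1R)-3-[(dimethylamino)methylidene]-1-methyl-2,6-dioxo-4-[(trifluoromethanesulfonyl)oxy]cyclohex-4-en-1-yl 2,4-bis(methoxymethoxy)-6-methylbenzoate | CN(C)C=C1C(OS(=O)(=O)C(F)(F)F)=CC(=O)[C@@](C)(OC(=O)c2c(C)cc(OCOC)cc2OCOC)C1=O | intermediate
18 | 3-(trimethylsilyl)prop-2-ynal | C[Si](C)(C)C#CC=O | starting material
19 | tert-butyl 2-(diethoxyphosphoryl)acetate | CCOP(=O)(OCC)CC(=O)OC(C)(C)C | starting material
20 | tert-butyl (2E)-5-(trimethylsilyl)pent-2-en-4-ynoate | C[Si](C)(C)C#C/C=C/C(=O)OC(C)(C)C | intermediate
21 | tert-butyl (2E)-pent-2-en-4-ynoate | C#C/C=C/C(=O)OC(C)(C)C | intermediate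
22 | (1R)-4-[(3E)-5-tert-butoxy-5-oxopent-3-en-1-yn-1-yl]-3-[(dimethylamino)methylidene]-1-methyl-2,6-dioxocyclohex-4-en-1-yl 2,4-bis(methoxymethoxy)-6-methylbenzoate | CN(C)C=C1C(C#C/C=C/C(=O)OC(C)(C)C)=CC(=O)[C@@](C)(OC(=O)c2c(C)cc(OCOC)cc2OCOC)C1=O | intermediate
23 | (1R)-4-[(3E)-5-tert-butoxy-5-oxopent-3-en-1-yn-1-yl]-3-(hydroxymethylidene)-1-methyl-2,6-dioxocyclohex-4-en-1-yl 2,4-bis(methoxymethoxy)-6-methylbenzoate | OC=C1C(C#C/C=C/C(=O)OC(C)(C)C)=CC(=O)[C@@](C)(OC(=O)c2c(C)cc(OCOC)cc2OCOC)C1=O | intermediate
24 | (7R)-3-[(1E)-3-tert-butoxy-3-oxoprop-1-en-1-yl]-7-methyl-6,8-dioxo-7,8-dihydro-6H-isochromen-7-yl 2,4-bis(methoxymethoxy)-6-methylbenzoate | Cc1cc(OCOC)cc(OCOC)c1C(=O)O[C@]1(C)C(=O)C=C2C=C(/C=C/C(=O)OC(C)(C)C)OC=C2C1=O | intermediate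
25 | mitorubrinic acid, (2E)-3-{(7R)-7-[(2,4-dihydroxy-6-methylbenzoyl)oxy]-7-methyl-6,8-dioxo-7,8-dihydro-6H-isochromen-3-yl}prop-2-enoic acid | Cc1cc(O)cc(O)c1C(=O)O[C@]1(C)C(=O)C=C2C=C(/C=C/C(=O)O)OC=C2C1=O | target

Total step count: 14. Longest linear sequence: 11 steps (steps 1, 2, 3, 5, 6, 7, 8, 9, 12, 13, 14, from 1 to 25).

Steps least certain to work

Step 8 (key step). The most likely failure is slow or oxygen-directed acylation of 14 by the neopentyl-type acid chloride, so that 13 is still present when the amide base is added and is then acylated at C5 instead of C8a, or the O-acyl isomer does not rearrange to 15. The fallback sets out from 13 and returns at 15. The acid chloride would be added at −78 °C to two equivalents of the lithium enolate of acetone in THF (Claisen-type acylation of a ketone enolate) to give the β-diketone F1; the second equivalent of enolate is consumed by the more acidic product. F1 would then be condensed at its central methylene, the only doubly activated position, with N,N-dimethylformamide dimethyl acetal in toluene at room temperature, which gives 15 with C1 introduced after the C8–C8a bond and not before it. F1 must not meet strong base before C1 is in place, because its dianion would close to a symmetric trione and the configuration would be lost; with the acetal reagent only the central carbon reacts.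

Step 9. The most likely failure is sulfonylation at the wrong enol oxygen (on C6) or at both, since the preference for the oxygen on C4a rests on steric and electronic arguments only. The fallback sets out from 16 and returns at 23, and uses chelation rather than electronics to tell the two oxygens apart. Brief treatment of 16 with dilute aqueous HCl in THF would give the hydroxymethylene trione F2, whose enol next to the formyl carbon is held in a hydrogen bond while the enol on C6 is free and more acidic. Silylation with triisopropylsilyl triflate and 2,6-lutidine at −78 °C should therefore give the C6 silyl enol ether F3, and the remaining chelated hydroxyl on C4a would be converted with Tf2O and pyridine into the C4a triflate F4. Sonogashira coupling of F4 with 21 under the conditions of step 12 would give the alkynyl aldehyde F5, and removal of the silyl group with Et3N·3HF releases 23, which closes to 24 as in step 13.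

Step 5. The most likely failure is a stalled esterification, because the tertiary hydroxyl and the 2,6-disubstituted acyl chloride are both hindered, together with decay of 10 by attack of its ortho acetal oxygen on the acyl chloride carbon. The fallback sets out from 6 and returns at 11, and builds the arene on the ester instead of acylating with it. The diketo-dioxinone F6 (made beforehand by two Claisen-type acylations from commercial 2,2,6-trimethyl-4H-1,3-dioxin-4-one) would be heated with 6 in toluene at 110 °C; the acylketene set free is a small, neutral acyl donor of the kind that acylates tertiary alcohols, and gives the triketo ester F7. Treatment with Et3N and then dilute acid should effect the aldol closure and aromatisation to the free orsellinate F8, and alkylation of both phenols with MOMCl and iPr2NEt gives 11.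

Step 13. The most likely failure is ring closure in the 5-exo sense onto C4, or incomplete exchange of nitrogen for oxygen at C1 with partial loss of the acetal groups on prolonged acid contact. The fallback sets out from 22 and returns at 24, and brings the ring oxygen in at C3 instead of C1. Hydration of the ynenone with Ph3PAuNTf2 (cat.) in wet dioxane should place the oxygen on C3, the δ-carbon of the dienone, and give the C3 ketone F9; catalytic TsOH in CH2Cl2 would then let the C3 enol oxygen attack C1 and expel dimethylamine, a carbonyl condensation of the type that forms γ-pyrones from enaminones, giving 24.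

Further compounds

F1 | step 8 | methyl (2S)-2-{[2,4-bis(methoxymethoxy)-6-methylbenzoyl]oxy}-2-methyl-3,5-dioxohexanoate | COC(=O)[C@@](C)(OC(=O)c1c(C)cc(OCOC)cc1OCOC)C(=O)CC(C)=O
F2 | step 9 | (1R)-3-(hydroxymethylidene)-1-methyl-2,4,6-trioxocyclohexyl 2,4-bis(methoxymethoxy)-6-methylbenzoate | OC=C1C(=O)CC(=O)[C@@](C)(OC(=O)c2c(C)cc(OCOC)cc2OCOC)C1=O
F3 | step 9 | (1R)-3-formyl-4-hydroxy-1-methyl-2-oxo-6-{[tri(propan-2-yl)silyl]oxy}cyclohexa-3,5-dien-1-yl 2,4-bis(methoxymethoxy)-6-methylbenzoate | O=CC1=C(O)C=C(O[Si](C(C)C)(C(C)C)C(C)C)[C@@](C)(OC(=O)c2c(C)cc(OCOC)cc2OCOC)C1=O
F4 | step 9 | (1R)-3-formyl-1-methyl-2-oxo-4-[(trifluoromethanesulfonyl)oxy]-6-{[tri(propan-2-yl)silyl]oxy}cyclohexa-3,5-dien-1-yl 2,4-bis(methoxymethoxy)-6-methylbenzoate | O=CC1=C(OS(=O)(=O)C(F)(F)F)C=C(O[Si](C(C)C)(C(C)C)C(C)C)[C@@](C)(OC(=O)c2c(C)cc(OCOC)cc2OCOC)C1=O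
F5 | step 9 | (1R)-4-[(3E)-5-tert-butoxy-5-oxopent-3-en-1-yn-1-yl]-3-formyl-1-methyl-2-oxo-6-{[tri(propan-2-yl)silyl]oxy}cyclohexa-3,5-dien-1-yl 2,4-bis(methoxymethoxy)-6-methylbenzoate | O=CC1=C(C#C/C=C/C(=O)OC(C)(C)C)C=C(O[Si](C(C)C)(C(C)C)C(C)C)[C@@](C)(OC(=O)c2c(C)cc(OCOC)cc2OCOC)C1=O
F6 | step 5 | 6-(2,4-dioxopentyl)-2,2-dimethyl-4H-1,3-dioxin-4-one | CC(=O)CC(=O)CC1=CC(=O)OC(C)(C)O1
F7 | step 5 | benzyl methyl (2R)-2-methyl-2-[(3,5,7-trioxooctanoyl)oxy]propanedioate | COC(=O)[C@@](C)(OC(=O)CC(=O)CC(=O)CC(C)=O)C(=O)OCc1ccccc1
F8 | step 5 | benzyl methyl (2R)-2-[(2,4-dihydroxy-6-methylbenzoyl)oxy]-2-methylpropanedioate | COC(=O)[C@@](C)(OC(=O)c1c(C)cc(O)cc1O)C(=O)OCc1ccccc1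
F9 | step 13 | (1R)-4-[(3E)-5-tert-butoxy-2,5-dioxopent-3-en-1-yl]-3-[(dimethylamino)methylidene]-1-methyl-2,6-dioxocyclohex-4-en-1-yl 2,4-bis(methoxymethoxy)-6-methylbenzoate | CN(C)C=C1C(CC(=O)/C=C/C(=O)OC(C)(C)C)=CC(=O)[C@@](C)(OC(=O)c2c(C)cc(OCOC)cc2OCOC)C1=O
A1 | alternative 1 | mitorubrinic acid tert-butyl ester | Cc1cc(O)cc(O)c1C(=O)O[C@]1(C)C(=O)C=C2C=C(/C=C/C(=O)OC(C)(C)C)OC=C2C1=O
A2 | alternative 1 | 6-(2,4-dioxopentyl)-2,2-dimethyl-4H-1,3-dioxin-4-one | CC(=O)CC(=O)CC1=CC(=O)OC(C)(C)O1
A3 | alternative 1 | tert-butyl (2E)-3-[(7R)-7-hydroxy-7-methyl-6,8-dioxo-7,8-dihydro-6H-isochromen-3-yl]prop-2-enoate | O[C@]1(C)C(=O)C=C2C=C(/C=C/C(=O)OC(C)(C)C)OC=C2C1=O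
A4 | alternative 2 | 2,4-dihydroxy-3-methyl-6-{[5-(trimethylsilyl)furan-2-yl]methyl}benzaldehyde | Cc1c(O)cc(Cc2ccc([Si](C)(C)C)o2)c(C=O)c1O
A5 | alternative 2 | 2,4-dihydroxy-6-[(2-hydroxy-5-oxo-2,5-dihydrofuran-2-yl)methyl]-3-methylbenzaldehyde | Cc1c(O)cc(CC2(O)C=CC(=O)O2)c(C=O)c1O
A6 | alternative 2 | (2E)-3-(6-hydroxy-7-methyl-8-oxo-8H-isochromen-3-yl)prop-2-enoic acid | CC1=C(O)C=C2C=C(/C=C/C(=O)O)OC=C2C1=O
A7 | alternative 3 | tert-butyl (2E)-3-[4-(2,3-dioxobutylidene)-5-formyl-4H-pyran-2-yl]prop-2-enoate | CC(=O)C(=O)C=C1C=C(/C=C/C(=O)OC(C)(C)C)OC=C1C=O
A8 | alternative 3 | tert-butyl (2E)-3-[(7R)-7-hydroxy-7-methyl-6,8-dioxo-7,8-dihydro-6H-isochromen-3-yl]prop-2-enoate | O[C@]1(C)C(=O)C=C2C=C(/C=C/C(=O)OC(C)(C)C)OC=C2C1=O
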